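**Retrosynthetic overview**
- The target is (−)-epicatechin-(4β→8)-(−)-epiafzelechin; the last step is global hydrogenolysis of its hepta-O-benzyl ether.
- The interflavan C4–C8 bond is cut next: a Friedel–Crafts coupling of a C4-activated tetra-O-benzyl-epicatechin (upper unit, made from commercial (−)-epicatechin) with tri-O-benzyl-epiafzelechin (lower unit).
- The lower unit comes from a proposed new dynamic kinetic transfer hydrogenation of a racemic flavan-3-one, which sets its C2 and C3 together.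
- The flavan-3-one comes from a flav-3-ene (hydroboration–oxidation, then alcohol oxidation), the flav-3-ene from a 2'-hydroxychalcone, and the chalcone from an acetophenone and an aldehyde.
- Ring order: lower rings A and B arrive preformed, lower ring C is closed by reductive cyclisation of the chalcone, the upper rings A, B and C come from the chiral pool, and the two halves are joined last.

Assumption: (−)-epicatechin is bought as the chiral-pool source of the upper unit; racemic compounds are named rac and drawn as one enantiomer or without stereo marks.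

**Step 1**
Reactants: 1 2',4',6'-trihydroxyacetophenone
Product: 2 1-[2,4-bis(benzyloxy)-6-hydroxyphenyl]ethanone
Conditions: BnBr (2.05 equiv), K2CO3 (2.2 equiv), DMF, 0 °C to rt, 16 h
Reagents that add atoms: benzyl bromide, BrCc1ccccc1
Why: Williamson ether synthesis in which one ortho hydroxyl stays hydrogen-bonded to the acetyl carbonyl and is too poorly nucleophilic to react, so only the other two phenols are benzylated.

**Step 2**
Reactants: 2 1-[2,4-bis(benzyloxy)-6-hydroxyphenyl]ethanone; 3 4-(benzyloxy)benzaldehyde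
Product: 4 (E)-1-[2,4-bis(benzyloxy)-6-hydroxyphenyl]-3-[4-(benzyloxy)phenyl]prop-2-en-1-one
Conditions: KOH (50% aq.), EtOH/THF, rt, 36 h; then 1 M HCl
Reagents that add atoms: none
Why: Claisen–Schmidt condensation of a methyl ketone with a non-enolisable aldehyde, whose E1cB dehydration gives only the conjugated (E)-enone.

**Step 3**
Reactants: 4 (E)-1-[2,4-bis(benzyloxy)-6-hydroxyphenyl]-3-[4-(benzyloxy)phenyl]prop-2-en-1-one
Product: 6 rac-5,7-bis(benzyloxy)-2-[4-(benzyloxy)phenyl]-2H-chromene, via allylic alcohol 5 (not isolated)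
Conditions: NaBH4 (3 equiv), THF/2-propanol, 60 °C; then AcOH, rt
Reagents that add atoms: none
Why: Borohydride 1,2-reduction of the 2'-hydroxychalcone gives an allylic alcohol benzylic to the trioxygenated ring A, which loses water readily while the phenol oxygen closes ring C at the cinnamyl carbon (reductive cyclisation of 2'-hydroxychalcones to flav-3-enes), forming C2 as a racemate.

**Step 4**
Reactants: 6 rac-5,7-bis(benzyloxy)-2-[4-(benzyloxy)phenyl]-2H-chromene
Product: 8 rac-(2R,3S)-5,7-bis(benzyloxy)-2-[4-(benzyloxy)phenyl]chroman-3-ol, via C3 alkylborane 7 (not isolated)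
Conditions: BH3·THF (1.5 equiv), THF, 0 °C to rt; then NaOH, H2O2, 0 °C to rt
Reagents that add atoms: hydrogen peroxide, OO
Why: Hydroboration–oxidation in which boron adds to C3, the carbon remote from the electron-rich ring A (styrene regiochemistry), on the face opposite the C2 aryl group, and the C–B bond is oxidised with retention, giving the racemic 2,3-trans alcohol.

**Step 5**
Reactants: 8 rac-(2R,3S)-5,7-bis(benzyloxy)-2-[4-(benzyloxy)phenyl]chroman-3-ol
Product: 9 rac-5,7-bis(benzyloxy)-2-[4-(benzyloxy)phenyl]chroman-3-one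
Conditions: Dess–Martin periodinane (1.3 equiv), wet CH2Cl2, rt, 1 h
Reagents that add atoms: none
Why: Dess–Martin oxidation of a secondary alcohol under neutral conditions that leave the benzyl ethers and ring A untouched; C3 is erased and C2 becomes epimerisable, as needed for the next step.

**Step 6**
Reactants: 9 rac-5,7-bis(benzyloxy)-2-[4-(benzyloxy)phenyl]chroman-3-one
Product: 11 (2R,3R)-5,7-bis(benzyloxy)-2-[4-(benzyloxy)phenyl]chroman-3-ol, via achiral enol 10 (not isolated)
Conditions: RuCl[(R,R)-TsDPEN](p-cymene) (2 mol %), HCO2H/Et3N (1:1), DMF, 35 °C, under argon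
Reagents that add atoms: none
Why: Proposed new method: dynamic kinetic resolution by asymmetric transfer hydrogenation of a flavan-3-one, a substrate class on which it has not been shown; the C2–H of 9 is benzylic, α to the ketone and α to the ring oxygen, so Et3N interconverts the two enantiomers through enol 10 faster than either is reduced, while the ruthenium hydride (outer-sphere concerted Ru–H/N–H transfer through a six-membered transition state) attacks the carbonyl face opposite the pseudo-equatorial C2 aryl group (equatorial attack of a bulky hydride, hence 2,3-cis) and, with the (R,R) ligand, the face that puts the aryloxy-bearing C2 side next to the η6-arene (C–H/π contact, as for the aryl of an aryl ketone), a combination open only to the (2R)-ketone, so C2 = R and C3 = R are set together; the closest known reactions are Noyori–Ikariya transfer hydrogenation, hydrogenation of 2-aryl- and 2-alkoxycycloalkanones to cis-alcohols with dynamic kinetic resolution, and transfer hydrogenation of α-aryloxy ketones.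

**Step 7**
Reactants: 12 (−)-epicatechin
Product: 13 (2R,3R)-5,7-bis(benzyloxy)-2-[3,4-bis(benzyloxy)phenyl]chroman-3-ol
Conditions: BnBr (4.4 equiv), K2CO3 (5 equiv), DMF, −10 °C to rt, under argon
Reagents that add atoms: benzyl bromide, BrCc1ccccc1
Why: Williamson etherification of the four phenols with carbonate, which does not deprotonate the C3 alcohol, while low temperature and quick capping of the 4'-phenol suppress base-induced C2 epimerisation, so C2 and C3 of the upper unit are carried over from the chiral pool.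

**Step 8**
Reactants: 13 (2R,3R)-5,7-bis(benzyloxy)-2-[3,4-bis(benzyloxy)phenyl]chroman-3-ol
Product: 15 (2R,3R,4S)-5,7-bis(benzyloxy)-2-[3,4-bis(benzyloxy)phenyl]-4-(2-ethoxyethoxy)chroman-3-ol, via C4 cation 14 (not isolated)
Conditions: DDQ (2.0 equiv), EtOCH2CH2OH (5 equiv), CH2Cl2, rt, 2 h
Reagents that add atoms: 2-ethoxyethanol, CCOCCO
Why: DDQ benzylic C–H oxidation in which hydride abstraction from C4 gives a cation stabilised by the 5,7-dioxygenated ring A, and the alcohol adds on the face opposite the cis C2 aryl and C3 hydroxyl groups, giving only the 4β ether (3,4-trans); benzyl ethers resist DDQ.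

**Step 9**
Reactants: 15 (2R,3R,4S)-5,7-bis(benzyloxy)-2-[3,4-bis(benzyloxy)phenyl]-4-(2-ethoxyethoxy)chroman-3-ol; 11 (2R,3R)-5,7-bis(benzyloxy)-2-[4-(benzyloxy)phenyl]chroman-3-ol (3 equiv, excess recovered)
Product: 16 5,7,3',4'-tetra-O-benzyl-(−)-epicatechin-(4β→8)-5,7,4'-tri-O-benzyl-(−)-epiafzelechin
Conditions: TMSOTf (0.2 equiv), CH2Cl2, −78 °C, 10 min; then sat. aq. NaHCO3
Reagents that add atoms: none
Why: Lewis acid-promoted Friedel–Crafts alkylation (interflavan coupling) in which TMSOTf ionises the C4 ether of 15 back to the ring A-stabilised cation 14 already met in step 8, and the most nucleophilic, least hindered position C8 of ring A of 11 attacks it from the β face, opposite the C2 aryl and C3 hydroxyl groups, setting upper C4 as R (3,4-trans, 4β→8), while excess 11 suppresses oligomers.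

**Step 10**
Reactants: 16 5,7,3',4'-tetra-O-benzyl-(−)-epicatechin-(4β→8)-5,7,4'-tri-O-benzyl-(−)-epiafzelechin
Product: 17 (−)-epicatechin-(4β→8)-(−)-epiafzelechin (target)
Conditions: H2 (1 atm), Pd(OH)2/C, THF/MeOH/H2O (20:1:1), rt; then Sephadex LH-20
Reagents that add atoms: none
Why: Catalytic hydrogenolysis of the seven benzyl ethers, which touches no stereocentre and leaves the ring C ethers and the interflavan C–C bond intact at 1 atm and rt.

**Compound list**
1 | 2',4',6'-trihydroxyacetophenone | CC(=O)c1c(O)cc(O)cc1O | starting material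
2 | 1-[2,4-bis(benzyloxy)-6-hydroxyphenyl]ethanone | CC(=O)c1c(O)cc(OCc2ccccc2)cc1OCc1ccccc1 | intermediate
3 | 4-(benzyloxy)benzaldehyde | O=Cc1ccc(OCc2ccccc2)cc1 | starting material
4 | (E)-1-[2,4-bis(benzyloxy)-6-hydroxyphenyl]-3-[4-(benzyloxy)phenyl]prop-2-en-1-one (chalcone) | O=C(/C=C/c1ccc(OCc2ccccc2)cc1)c1c(O)cc(OCc2ccccc2)cc1OCc1ccccc1 | intermediate
5 | rac-(E)-1-[2,4-bis(benzyloxy)-6-hydroxyphenyl]-3-[4-(benzyloxy)phenyl]prop-2-en-1-ol | OC(/C=C/c1ccc(OCc2ccccc2)cc1)c1c(O)cc(OCc2ccccc2)cc1OCc1ccccc1 | intermediate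
6 | rac-5,7-bis(benzyloxy)-2-[4-(benzyloxy)phenyl]-2H-chromene (flav-3-ene) | C1(c2ccc(OCc3ccccc3)cc2)Oc2cc(OCc3ccccc3)cc(OCc3ccccc3)c2C=C1 | intermediate
7 | rac-[(2,3-trans)-5,7-bis(benzyloxy)-2-[4-(benzyloxy)phenyl]chroman-3-yl]borane | B[C@H]1Cc2c(OCc3ccccc3)cc(OCc3ccccc3)cc2O[C@@H]1c1ccc(OCc2ccccc2)cc1 | intermediate
8 | rac-(2R,3S)-5,7-bis(benzyloxy)-2-[4-(benzyloxy)phenyl]chroman-3-ol (2,3-trans) | O[C@H]1Cc2c(OCc3ccccc3)cc(OCc3ccccc3)cc2O[C@@H]1c1ccc(OCc2ccccc2)cc1 | intermediate
9 | rac-5,7-bis(benzyloxy)-2-[4-(benzyloxy)phenyl]chroman-3-one | O=C1Cc2c(OCc3ccccc3)cc(OCc3ccccc3)cc2OC1c1ccc(OCc2ccccc2)cc1 | intermediate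
10 | 5,7-bis(benzyloxy)-2-[4-(benzyloxy)phenyl]-4H-chromen-3-ol (achiral enol) | OC1=C(c2ccc(OCc3ccccc3)cc2)Oc2cc(OCc3ccccc3)cc(OCc3ccccc3)c2C1 | intermediate
11 | (2R,3R)-5,7-bis(benzyloxy)-2-[4-(benzyloxy)phenyl]chroman-3-ol (5,7,4'-tri-O-benzyl-(−)-epiafzelechin, 2,3-cis) | O[C@@H]1Cc2c(OCc3ccccc3)cc(OCc3ccccc3)cc2O[C@@H]1c1ccc(OCc2ccccc2)cc1 | intermediate
12 | (−)-epicatechin, (2R,3R)-2-(3,4-dihydroxyphenyl)chroman-3,5,7-triol | O[C@@H]1Cc2c(O)cc(O)cc2O[C@@H]1c1ccc(O)c(O)c1 | starting material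
13 | (2R,3R)-5,7-bis(benzyloxy)-2-[3,4-bis(benzyloxy)phenyl]chroman-3-ol (5,7,3',4'-tetra-O-benzyl-(−)-epicatechin) | O[C@@H]1Cc2c(OCc3ccccc3)cc(OCc3ccccc3)cc2O[C@@H]1c1ccc(OCc2ccccc2)c(OCc2ccccc2)c1 | intermediate
14 | (2R,3R)-5,7-bis(benzyloxy)-2-[3,4-bis(benzyloxy)phenyl]-3-hydroxychroman-4-ylium (C4 cation) | O[C@@H]1[CH+]c2c(OCc3ccccc3)cc(OCc3ccccc3)cc2O[C@@H]1c1ccc(OCc2ccccc2)c(OCc2ccccc2)c1 | intermediate
15 | (2R,3R,4S)-5,7-bis(benzyloxy)-2-[3,4-bis(benzyloxy)phenyl]-4-(2-ethoxyethoxy)chroman-3-ol (4β ether, 2,3-cis-3,4-trans) | CCOCCO[C@H]1c2c(OCc3ccccc3)cc(OCc3ccccc3)cc2O[C@H](c2ccc(OCc3ccccc3)c(OCc3ccccc3)c2)[C@@H]1O | intermediate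
16 | (2R,3R,4R)-5,7-bis(benzyloxy)-2-[3,4-bis(benzyloxy)phenyl]-4-[(2R,3R)-5,7-bis(benzyloxy)-2-[4-(benzyloxy)phenyl]-3-hydroxychroman-8-yl]chroman-3-ol (hepta-O-benzyl dimer) | c1ccccc1COc1ccc([C@H]2Oc3c(c(OCc4ccccc4)cc(OCc4ccccc4)c3[C@H]3c4c(OCc5ccccc5)cc(OCc5ccccc5)cc4O[C@H](c4ccc(OCc5ccccc5)c(OCc5ccccc5)c4)[C@@H]3O)C[C@H]2O)cc1 | intermediate
17 | (2R,3R,4R)-2-(3,4-dihydroxyphenyl)-4-[(2R,3R)-3,5,7-trihydroxy-2-(4-hydroxyphenyl)chroman-8-yl]chroman-3,5,7-triol, (−)-epicatechin-(4β→8)-(−)-epiafzelechin | Oc1ccc([C@H]2Oc3c(c(O)cc(O)c3[C@H]3c4c(O)cc(O)cc4O[C@H](c4ccc(O)c(O)c4)[C@@H]3O)C[C@H]2O)cc1 | target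

**Summary**
Total step count: 10. Longest linear sequence: 8 steps (steps 1 to 6, then 9 and 10).

**Three steps most likely to fail**

Step 3 (reductive cyclisation to flav-3-ene 6). The chelated enone can undergo 1,4-reduction to the dihydrochalcone, and the electron-rich flavene is acid-labile. The fallback sets out from chalcone 4 and comes back at 6. NaOAc in refluxing EtOH closes ring C by oxa-Michael addition to give rac-5,7-bis(benzyloxy)-2-[4-(benzyloxy)phenyl]chroman-4-one F1. NaBH4 in THF/MeOH at 0 °C reduces this to rac-(2,4-cis)-5,7-bis(benzyloxy)-2-[4-(benzyloxy)phenyl]chroman-4-ol F2. Pyridinium p-toluenesulfonate (cat.) in toluene at 80 °C then dehydrates the ring A-activated benzylic alcohol to 6.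

Step 6 (the proposed new step). The sense and level of enantioselection on a ketone flanked by two sp3 carbons are unknown; the (R,R) choice rests on a model, and the configuration of 11 must be confirmed by rotation and chiral HPLC. C2 racemisation could also lag behind reduction, and enol 10 is air-sensitive. The fallback uses known chemistry, sets out from ketone 9 and comes back at 11. LiBH(s-Bu)3 in THF at −78 °C reduces 9 from the face opposite the C2 aryl group to the racemic 2,3-cis alcohol, which is 11 and its mirror image (2S,3S)-5,7-bis(benzyloxy)-2-[4-(benzyloxy)phenyl]chroman-3-ol F3 in equal amounts. Preparative HPLC on a cellulose tris(3,5-dimethylphenylcarbamate) phase separates them. The unwanted enantiomer is recycled by Dess–Martin oxidation, which returns 9 after Et3N-mediated racemisation.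

Step 9 (interflavan coupling). The C6 regioisomer and oligomers can form, because the electrophile and the product are themselves nucleophiles. The fallback sets out from 13 and comes back at target 17. NBS (1.0 equiv) in CH2Cl2 at −40 °C brominates the most reactive position C8 to give 8-bromo-5,7,3',4'-tetra-O-benzyl-(−)-epicatechin F4. DDQ and 2-ethoxyethanol in CH2Cl2 then give 8-bromo-4β-(2-ethoxyethoxy)-5,7,3',4'-tetra-O-benzyl-(−)-epicatechin F5, which cannot alkylate itself. TMSOTf in CH2Cl2 at −40 °C with 11 (1.2 equiv) gives the bromo-capped dimer 8-bromo-5,7,3',4'-tetra-O-benzyl-(−)-epicatechin-(4β→8)-5,7,4'-tri-O-benzyl-(−)-epiafzelechin F6. H2, Pd(OH)2/C and Et3N in THF/MeOH/H2O remove the bromine and the seven benzyl groups together to give 17.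

**Further compounds**
F1 | step 3 | rac-5,7-bis(benzyloxy)-2-[4-(benzyloxy)phenyl]chroman-4-one | O=C1CC(c2ccc(OCc3ccccc3)cc2)Oc2cc(OCc3ccccc3)cc(OCc3ccccc3)c12
F2 | step 3 | rac-(2,4-cis)-5,7-bis(benzyloxy)-2-[4-(benzyloxy)phenyl]chroman-4-ol | O[C@@H]1C[C@H](c2ccc(OCc3ccccc3)cc2)Oc2cc(OCc3ccccc3)cc(OCc3ccccc3)c21
F3 | step 6 | (2S,3S)-5,7-bis(benzyloxy)-2-[4-(benzyloxy)phenyl]chroman-3-ol | O[C@H]1Cc2c(OCc3ccccc3)cc(OCc3ccccc3)cc2O[C@H]1c1ccc(OCc2ccccc2)cc1
F4 | step 9 | 8-bromo-5,7,3',4'-tetra-O-benzyl-(−)-epicatechin | O[C@@H]1Cc2c(OCc3ccccc3)cc(OCc3ccccc3)c(Br)c2O[C@@H]1c1ccc(OCc2ccccc2)c(OCc2ccccc2)c1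
F5 | step 9 | 8-bromo-4β-(2-ethoxyethoxy)-5,7,3',4'-tetra-O-benzyl-(−)-epicatechin | CCOCCO[C@H]1c2c(OCc3ccccc3)cc(OCc3ccccc3)c(Br)c2O[C@H](c2ccc(OCc3ccccc3)c(OCc3ccccc3)c2)[C@@H]1O
F6 | step 9 | 8-bromo-5,7,3',4'-tetra-O-benzyl-(−)-epicatechin-(4β→8)-5,7,4'-tri-O-benzyl-(−)-epiafzelechin | c1ccccc1COc1ccc([C@H]2Oc3c(c(OCc4ccccc4)cc(OCc4ccccc4)c3[C@H]3c4c(OCc5ccccc5)cc(OCc5ccccc5)c(Br)c4O[C@H](c4ccc(OCc5ccccc5)c(OCc5ccccc5)c4)[C@@H]3O)C[C@H]2O)cc1
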